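**Plan**

1. Locants: sphingoid chain C1–C17 (cyclopropane = C12, C13 and one CH2), acyl chain C1'–C25' (C1' = amide C=O). Retrosynthetic cuts, in order: acyl C6'–C7' (C19 tail off), amide N–C1', C2–N, the C6=C7 double bond, C10–C11, and the ring bonds C12–C13 and C12–CH2.
2. Forward: the cyclopropane (the only ring) is closed first from an epoxide and a phosphonoacetate and its side chain is grown to a C7 aldehyde. This is joined at C6=C7 to a galactal-derived C1–C6 azido sulfone, a six-carbon acyl stub is attached as the amide, the C19 tail is added last, and all benzyl groups are then removed.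
3. Stereochemistry: C3/C4 are C4/C3 of D-galactal; C2 comes from SN2 azide inversion at galactal C5; C2' comes from (R)-2-aminohex-5-enoic acid (diazotisation with retention); C12/C13 come from (R)-1,2-epoxyhexane (inversion at C13, trans ring closure); 6E comes from a Julia–Kocienski olefination.
4. Enabling feature: the C6'–C7' bond lies inside the unfunctionalised polymethylene run C3'–C25', four CH2 groups beyond carbinol C2', so a terminal C5'=C6' vinyl group on the acyl stub is the whole precursor. The only competing sites, the 1,2-disubstituted C6=C7 alkene and the trans-1,2-dialkylcyclopropane ring, should not react with 9-BBN or Pd(0)/PCy3 at room temperature.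
5. Key event: one-pot anti-Markovnikov hydroboration and sp3–sp3 Suzuki–Miyaura coupling with 1-bromononadecane on the complete, benzyl-capped polar core. All six stereocentres, the E-alkene and the ring are therefore built on short intermediates, and the benzyl helpers leave in the final step.

Key step: step 16

Remark: compounds 5 and 19 are taken as catalogue compounds (5 is otherwise made from 4-bromobutan-1-ol and PPh3, not counted).

**Route**

Step 1
Reactants: 1 (R)-1,2-epoxyhexane; 2 triethyl phosphonoacetate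
Product: 3 ethyl (1S,2S)-2-butylcyclopropane-1-carboxylate
Conditions: NaH, DME, rt; then 1, 130 °C (sealed vessel)
Reagents that add atoms: none
Why: Wadsworth–Emmons cyclopropanation, in which the phosphonoacetate anion opens the epoxide at CH2, the phosphoryl group migrates from carbon to oxygen and the ester enolate closes the ring by 3-exo-tet SN2 displacement of phosphate with inversion at the butyl-bearing carbon, so the (R)-epoxide should give the (2S) centre and the trans-selective closure the (1S) centre.

Step 2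
Reactants: 3 ethyl (1S,2S)-2-butylcyclopropane-1-carboxylate
Product: 4 (1S,2S)-2-butylcyclopropane-1-carbaldehyde
Conditions: DIBAL-H (1.05 equiv), CH2Cl2, −78 °C; Rochelle salt work-up
Reagents that add atoms: none
Why: Partial ester reduction with DIBAL-H should stop at the aldehyde because the tetrahedral aluminium hemiacetal persists at −78 °C, and the trans ring is the thermodynamic isomer so the α-centre is not at risk.

Step 3
Reactants: 4 (1S,2S)-2-butylcyclopropane-1-carbaldehyde; 5 (4-hydroxybutyl)triphenylphosphonium bromide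
Product: 6 (Z)-5-[(1S,2S)-2-butylcyclopropyl]pent-4-en-1-ol
Conditions: 5, NaHMDS (2.1 equiv), THF, 0 °C; then 4, −78 °C to rt
Reagents that add atoms: none
Why: Wittig olefination with the non-stabilised oxido-ylide attaches C7–C10 in one operation by forming C10=C11, whose geometry is irrelevant because it is reduced next, and the cold conditions should leave both ring stereocentres untouched.

Step 4
Reactants: 6 (Z)-5-[(1S,2S)-2-butylcyclopropyl]pent-4-en-1-ol
Product: 7 5-[(1S,2S)-2-butylcyclopropyl]pentan-1-ol
Conditions: TsNHNH2, NaOAc, DME/H2O, reflux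
Reagents that add atoms: none
Why: Diimide reduction transfers H2 to the C10=C11 alkene in a concerted syn fashion without metal-hydride or radical intermediates, so the adjacent cyclopropane, which hydrogenation over Pd could open, should survive with both stereocentres intact.

Step 5
Reactants: 7 5-[(1S,2S)-2-butylcyclopropyl]pentan-1-ol
Product: 8 5-[(1S,2S)-2-butylcyclopropyl]pentanal
Conditions: TEMPO (cat.), PhI(OAc)2, CH2Cl2, rt
Reagents that add atoms: none
Why: TEMPO/oxoammonium oxidation of the primary alcohol should stop at the aldehyde under anhydrous conditions and does not affect the cyclopropane.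

Step 6
Reactants: 9 3,4,6-tri-O-benzyl-D-galactal
Product: 10 3,4,6-tri-O-benzyl-2-deoxy-D-lyxo-hexopyranose (anomeric mixture)
Conditions: PPh3·HBr (cat.), H2O, THF, rt
Reagents that add atoms: water, O
Why: Acid-catalysed hydration of the glycal enol ether (protonation at C2, capture of the oxocarbenium ion by water) should give the 2-deoxy lactol, whose sugar C3, C4 and C5 centres (future sphingoid C4, C3 and C2) are not involved.

Step 7
Reactants: 10 3,4,6-tri-O-benzyl-2-deoxy-D-lyxo-hexopyranose
Product: 11 (3R,4S,5R)-3,4,6-tris(benzyloxy)hexane-1,5-diol (3,4,6-tri-O-benzyl-2-deoxy-D-lyxo-hexitol)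
Conditions: NaBH4, EtOH, 0 °C to rt
Reagents that add atoms: none
Why: Borohydride reduction of the open-chain aldehyde tautomer of the lactol gives the acyclic diol, which frees the former ring oxygen as the secondary hydroxyl at sphingoid C2 and sets it apart from the new primary hydroxyl at sphingoid C6.

Step 8
Reactants: 11 (3R,4S,5R)-3,4,6-tris(benzyloxy)hexane-1,5-diol
Product: 12 (2R,3S,4R)-1,3,4-tris(benzyloxy)-6-[(1-phenyl-1H-tetrazol-5-yl)sulfanyl]hexan-2-ol
Conditions: 1-phenyl-1H-tetrazole-5-thiol, PPh3, DIAD, THF, 0 °C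
Reagents that add atoms: 1-phenyl-1H-tetrazole-5-thiol, Sc1nnnn1-c1ccccc1
Why: Mitsunobu thioetherification with the acidic tetrazole thiol should be selective for the unhindered primary hydroxyl over the flanked secondary one, and it installs the Julia–Kocienski activating group that is expelled again in step 11.

Step 9
Reactants: 12 (2R,3S,4R)-1,3,4-tris(benzyloxy)-6-[(1-phenyl-1H-tetrazol-5-yl)sulfanyl]hexan-2-ol
Product: 14 5-{[(3R,4S,5S)-5-azido-3,4,6-tris(benzyloxy)hexyl]sulfanyl}-1-phenyl-1H-tetrazole, via mesylate 13 (not isolated)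
Conditions: MsCl, Et3N, CH2Cl2, 0 °C; then NaN3, DMF, 80 °C
Reagents that add atoms: sodium azide, [Na+].[N-]=[N+]=[N-]; methanesulfonyl chloride, CS(=O)(=O)Cl (mesyl group of intermediate 13 only)
Why: SN2 displacement of the secondary mesylate by azide inverts the carbinol centre and so sets the (2S) configuration of sphingoid C2 with nitrogen in place, and it is run at the sulfide oxidation level because a tetrazolyl sulfone would be open to ipso attack by azide.

Step 10
Reactants: 14 5-{[(3R,4S,5S)-5-azido-3,4,6-tris(benzyloxy)hexyl]sulfanyl}-1-phenyl-1H-tetrazole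
Product: 15 5-{[(3R,4S,5S)-5-azido-3,4,6-tris(benzyloxy)hexyl]sulfonyl}-1-phenyl-1H-tetrazole
Conditions: (NH4)6Mo7O24·4H2O (cat.), 30% H2O2, EtOH, 0 °C to rt
Reagents that add atoms: hydrogen peroxide, OO
Why: Molybdate-catalysed peroxide oxidation should take the sulfide to the sulfone without affecting the azide, the benzyl ethers or any stereocentre.

Step 11
Reactants: 15 5-{[(3R,4S,5S)-5-azido-3,4,6-tris(benzyloxy)hexyl]sulfonyl}-1-phenyl-1H-tetrazole; 8 5-[(1S,2S)-2-butylcyclopropyl]pentanal
Product: 16 (2S,3S,4R,6E)-2-azido-1,3,4-tris(benzyloxy)-11-[(1S,2S)-2-butylcyclopropyl]undec-6-ene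
Conditions: KHMDS, DME, −60 °C; then 8, −60 °C to rt
Reagents that add atoms: none
Why: Julia–Kocienski olefination, in which the potassiated tetrazolyl sulfone adds to the unbranched aldehyde and Smiles rearrangement with anti elimination of SO2 and tetrazolone should give the C6=C7 alkene with E geometry (K+ in DME favours the anti adduct), while the 2-deoxy CH2 at C5 leaves no β-leaving group for E1cB loss.

Step 12
Reactants: 16 (2S,3S,4R,6E)-2-azido-1,3,4-tris(benzyloxy)-11-[(1S,2S)-2-butylcyclopropyl]undec-6-ene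
Product: 18 (2S,3S,4R,6E)-1,3,4-tris(benzyloxy)-11-[(1S,2S)-2-butylcyclopropyl]undec-6-en-2-amine, via iminophosphorane 17 (not isolated)
Conditions: PMe3 (1 M in THF), THF, rt; then H2O, 50 °C
Reagents that add atoms: trimethylphosphine, CP(C)C (phosphorus of intermediate 17 only)
Why: Staudinger reduction converts the hindered azide into the amine through the iminophosphorane with retention at C2 and without touching the alkene, the cyclopropane or the benzyl ethers, which catalytic hydrogenation would not spare.

Step 13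
Reactants: 19 (R)-2-aminohex-5-enoic acid
Product: 20 (R)-2-hydroxyhex-5-enoic acid
Conditions: NaNO2, 1 M H2SO4, 0 °C to rt
Reagents that add atoms: water, O
Why: Diazotisation of the α-amino acid proceeds with net retention, since the carboxylate displaces N2 to an α-lactone that water opens in a second inversion, so the R centre of the D-amino acid becomes the 2R hydroxy centre of the acyl chain.

Step 14
Reactants: 20 (R)-2-hydroxyhex-5-enoic acid
Product: 21 (R)-2-(benzyloxy)hex-5-enoic acid
Conditions: NaH (2.2 equiv), THF/DMF, 0 °C; BnBr (1.05 equiv), Bu4NI (cat.), rt; then aq. HCl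
Reagents that add atoms: benzyl bromide, BrCc1ccccc1
Why: Williamson etherification of the carboxylate–alkoxide dianion should take place at the more nucleophilic alkoxide, and because the acid stays as its carboxylate the α-hydrogen is not acidic enough for epimerisation.

Step 15
Reactants: 18 (2S,3S,4R,6E)-1,3,4-tris(benzyloxy)-11-[(1S,2S)-2-butylcyclopropyl]undec-6-en-2-amine; 21 (R)-2-(benzyloxy)hex-5-enoic acid
Product: 22 (2R)-2-(benzyloxy)-N-[(2S,3S,4R,6E)-1,3,4-tris(benzyloxy)-11-[(1S,2S)-2-butylcyclopropyl]undec-6-en-2-yl]hex-5-enamide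
Conditions: EDC·HCl, HOBt, i-Pr2NEt, CH2Cl2, 0 °C to rt
Reagents that add atoms: none
Why: Carbodiimide/HOBt amide coupling joins the amine and the α-alkoxy acid through the benzotriazolyl ester, which is not prone to epimerisation at C2'.

Step 16
Reactants: 22 (2R)-2-(benzyloxy)-N-[(2S,3S,4R,6E)-1,3,4-tris(benzyloxy)-11-[(1S,2S)-2-butylcyclopropyl]undec-6-en-2-yl]hex-5-enamide; 23 1-bromononadecane
Product: 25 (2R)-2-(benzyloxy)-N-[(2S,3S,4R,6E)-1,3,4-tris(benzyloxy)-11-[(1S,2S)-2-butylcyclopropyl]undec-6-en-2-yl]pentacosanamide, via B-alkyl-9-BBN adduct 24 (not isolated)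
Conditions: 9-BBN (0.5 M in THF, 1.3 equiv), THF, 0 °C to rt; then 23 (1.5 equiv), Pd(OAc)2 (5 mol %), PCy3 (10 mol %), K3PO4·H2O (1.5 equiv), THF, rt
Reagents that add atoms: 9-borabicyclo[3.3.1]nonane (9-BBN), B1C2CCCC1CCC2 (boryl group of intermediate 24 only; the product keeps one H from it)
Why: 9-BBN adds syn and anti-Markovnikov to the terminal C5'=C6' vinyl group to give the primary alkylborane 24, Pd(0)/PCy3 then enters the C–Br bond of 23 by an SN2-type oxidative addition, the base-activated borate transfers its primary alkyl group to palladium, and reductive elimination from the dialkylpalladium(II) forms the C6'–C7' sp3–sp3 bond. The closest known reaction type is the room-temperature B-alkyl Suzuki–Miyaura coupling of primary alkyl bromides bearing β-hydrogens with B-alkyl-9-BBN reagents under Pd/trialkylphosphine catalysis. No ring is closed and no stereocentre is created, and the existing centres (C2', C2, C3, C4, C12, C13) are remote from the reacting carbons and should not epimerise under the mild phosphate base. The selectivity needed is chemoselectivity, namely hydroboration of the monosubstituted alkene in the presence of the 1,2-disubstituted C6=C7 alkene, which the steric demand of 9-BBN and the benzyl capping of all four hydroxyls should secure, and transfer of the primary alkyl group and not a bicyclic B–C bond, which is inherent in 9-BBN. β-Hydride elimination should be held back by the bulky electron-rich PCy3, no radical or cyclopropylcarbinyl-metal species is involved so the cyclopropane is not at risk, and the hydrocarbon by-products from excess 23 are far less polar than 25.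

Step 17
Reactants: 25 (2R)-2-(benzyloxy)-N-[(2S,3S,4R,6E)-1,3,4-tris(benzyloxy)-11-[(1S,2S)-2-butylcyclopropyl]undec-6-en-2-yl]pentacosanamide
Product: 26 (2R)-N-[(2S,3S,4R,6E)-11-[(1S,2S)-2-butylcyclopropyl]-1,3,4-trihydroxyundec-6-en-2-yl]-2-hydroxypentacosanamide (CNP0280669.1)
Conditions: Na, NH3(l)/THF, −78 °C; then NH4Cl
Reagents that add atoms: none
Why: Birch-type dissolving-metal cleavage should remove all four benzyl ethers through their arene radical anions while the isolated E-alkene, the unconjugated cyclopropane and the deprotonated secondary amide are not reduced, which is why hydrogenolysis is avoided.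

**Compound list**

1 | (R)-1,2-epoxyhexane | CCCC[C@@H]1CO1 | starting material
2 | triethyl phosphonoacetate | CCOC(=O)CP(=O)(OCC)OCC | starting material
3 | ethyl (1S,2S)-2-butylcyclopropane-1-carboxylate | CCOC(=O)[C@H]1C[C@@H]1CCCC | intermediate
4 | (1S,2S)-2-butylcyclopropane-1-carbaldehyde | O=C[C@H]1C[C@@H]1CCCC | intermediate
5 | (4-hydroxybutyl)triphenylphosphonium bromide | OCCCC[P+](c1ccccc1)(c1ccccc1)c1ccccc1.[Br-] | starting material
6 | (Z)-5-[(1S,2S)-2-butylcyclopropyl]pent-4-en-1-ol | OCCC/C=C\[C@H]1C[C@@H]1CCCC | intermediate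
7 | 5-[(1S,2S)-2-butylcyclopropyl]pentan-1-ol | OCCCCC[C@H]1C[C@@H]1CCCC | intermediate
8 | 5-[(1S,2S)-2-butylcyclopropyl]pentanal | O=CCCCC[C@H]1C[C@@H]1CCCC | intermediate
9 | 3,4,6-tri-O-benzyl-D-galactal | O1[C@H](COCc2ccccc2)[C@H](OCc2ccccc2)[C@H](OCc2ccccc2)C=C1 | starting material
10 | 3,4,6-tri-O-benzyl-2-deoxy-D-lyxo-hexopyranose (anomeric mixture) | O1[C@H](COCc2ccccc2)[C@H](OCc2ccccc2)[C@H](OCc2ccccc2)CC1O | intermediate
11 | (3R,4S,5R)-3,4,6-tris(benzyloxy)hexane-1,5-diol | O[C@H](COCc1ccccc1)[C@H](OCc1ccccc1)[C@H](OCc1ccccc1)CCO | intermediate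
12 | (2R,3S,4R)-1,3,4-tris(benzyloxy)-6-[(1-phenyl-1H-tetrazol-5-yl)sulfanyl]hexan-2-ol | O[C@H](COCc1ccccc1)[C@H](OCc1ccccc1)[C@H](OCc1ccccc1)CCSc1nnnn1-c1ccccc1 | intermediate
13 | 2-O-methanesulfonate of 12 (not isolated) | CS(=O)(=O)O[C@H](COCc1ccccc1)[C@H](OCc1ccccc1)[C@H](OCc1ccccc1)CCSc1nnnn1-c1ccccc1 | intermediate
14 | 5-{[(3R,4S,5S)-5-azido-3,4,6-tris(benzyloxy)hexyl]sulfanyl}-1-phenyl-1H-tetrazole | [N-]=[N+]=N[C@@H](COCc1ccccc1)[C@H](OCc1ccccc1)[C@H](OCc1ccccc1)CCSc1nnnn1-c1ccccc1 | intermediate
15 | 5-{[(3R,4S,5S)-5-azido-3,4,6-tris(benzyloxy)hexyl]sulfonyl}-1-phenyl-1H-tetrazole | [N-]=[N+]=N[C@@H](COCc1ccccc1)[C@H](OCc1ccccc1)[C@H](OCc1ccccc1)CCS(=O)(=O)c1nnnn1-c1ccccc1 | intermediate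
16 | (2S,3S,4R,6E)-2-azido-1,3,4-tris(benzyloxy)-11-[(1S,2S)-2-butylcyclopropyl]undec-6-ene | [N-]=[N+]=N[C@@H](COCc1ccccc1)[C@H](OCc1ccccc1)[C@H](OCc1ccccc1)C/C=C/CCCC[C@H]1C[C@@H]1CCCC | intermediate
17 | N-(trimethyl-λ5-phosphanylidene) derivative of amine 18 (iminophosphorane, not isolated) | CP(C)(C)=N[C@@H](COCc1ccccc1)[C@H](OCc1ccccc1)[C@H](OCc1ccccc1)C/C=C/CCCC[C@H]1C[C@@H]1CCCC | intermediate
18 | (2S,3S,4R,6E)-1,3,4-tris(benzyloxy)-11-[(1S,2S)-2-butylcyclopropyl]undec-6-en-2-amine | N[C@@H](COCc1ccccc1)[C@H](OCc1ccccc1)[C@H](OCc1ccccc1)C/C=C/CCCC[C@H]1C[C@@H]1CCCC | intermediate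
19 | (R)-2-aminohex-5-enoic acid | C=CCC[C@@H](N)C(=O)O | starting material
20 | (R)-2-hydroxyhex-5-enoic acid | C=CCC[C@@H](O)C(=O)O | intermediate
21 | (R)-2-(benzyloxy)hex-5-enoic acid | C=CCC[C@@H](OCc1ccccc1)C(=O)O | intermediate
22 | (2R)-2-(benzyloxy)-N-[(2S,3S,4R,6E)-1,3,4-tris(benzyloxy)-11-[(1S,2S)-2-butylcyclopropyl]undec-6-en-2-yl]hex-5-enamide | C=CCC[C@@H](OCc1ccccc1)C(=O)N[C@@H](COCc1ccccc1)[C@H](OCc1ccccc1)[C@H](OCc1ccccc1)C/C=C/CCCC[C@H]1C[C@@H]1CCCC | intermediate
23 | 1-bromononadecane | CCCCCCCCCCCCCCCCCCCBr | starting material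
24 | B-alkyl-9-BBN adduct of 22 (9-borabicyclo[3.3.1]nonan-9-yl on C6' of the (2R)-2-(benzyloxy)hexanoyl chain, not isolated) | B1(C2CCCC1CCC2)CCCC[C@@H](OCc1ccccc1)C(=O)N[C@@H](COCc1ccccc1)[C@H](OCc1ccccc1)[C@H](OCc1ccccc1)C/C=C/CCCC[C@H]1C[C@@H]1CCCC | intermediate
25 | (2R)-2-(benzyloxy)-N-[(2S,3S,4R,6E)-1,3,4-tris(benzyloxy)-11-[(1S,2S)-2-butylcyclopropyl]undec-6-en-2-yl]pentacosanamide | CCCCCCCCCCCCCCCCCCCCCCC[C@@H](OCc1ccccc1)C(=O)N[C@@H](COCc1ccccc1)[C@H](OCc1ccccc1)[C@H](OCc1ccccc1)C/C=C/CCCC[C@H]1C[C@@H]1CCCC | intermediate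
26 | (2R)-N-[(2S,3S,4R,6E)-11-[(1S,2S)-2-butylcyclopropyl]-1,3,4-trihydroxyundec-6-en-2-yl]-2-hydroxypentacosanamide | CCCCCCCCCCCCCCCCCCCCCCC[C@@H](O)C(=O)N[C@@H](CO)[C@H](O)[C@H](O)C/C=C/CCCC[C@H]1C[C@@H]1CCCC | target

**Summary**

Total step count: 17. Longest linear sequence: 10 steps (steps 6–12, 15, 16, 17 from 9; equally steps 1–5, 11, 12, 15, 16, 17 from 1).

Steps most likely to fail:

1. Step 16. The hindered, Lewis-basic alkylborane may transmetalate slowly, so that β-hydride elimination or protodeboronation outruns C–C bond formation, or some hydroboration may occur at the C6=C7 alkene. The fallback sets out from 22 and returns at 25. 22 is hydroborated as before to 24, which is oxidised (NaBO3·4H2O, THF/H2O) to the 6-hydroxyhexanamide F1. Tosylation (TsCl, Et3N, DMAP, CH2Cl2) gives the primary tosylate F2. Copper-catalysed coupling (Li2CuCl4 cat., THF, −30 °C to rt) with nonadecylmagnesium bromide F3, made from 23 and Mg and used with one extra equivalent for the amide N–H, then forms the same C6'–C7' bond by SN2-type alkylation and gives 25.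

2. Step 11. The alkyl azide may decompose under the strongly basic conditions (deprotonation next to N3 with loss of N2, or attack of the sulfonyl carbanion on the azide), diverting material before olefination. The fallback sets out from 12 and returns at 16, and introduces nitrogen only after the olefination. Molybdate/H2O2 oxidation of 12 gives the hydroxy sulfone F4. Julia–Kocienski olefination of its dianion (KHMDS, 2.2 equiv, DME, −60 °C) with 8 gives the (E)-alkenol F5. Mesylation gives the mesylate F6, and NaN3 in DMF at 80 °C displaces it with inversion to give 16.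

3. Step 17. The lipophilic substrate may precipitate from liquid ammonia and be cleaved incompletely, or prolonged exposure may lead to over-reduction. The fallback sets out from 25 and arrives directly at 26 with no new compound. It replaces electron-transfer cleavage by Lewis-acid cleavage: BCl3 with pentamethylbenzene as benzyl-cation scavenger, CH2Cl2, −78 °C, which leaves isolated alkenes intact and should not open the unconjugated cyclopropane at this temperature.

Further compounds
F1 | step 16 | (2R)-2-(benzyloxy)-6-hydroxy-N-[(2S,3S,4R,6E)-1,3,4-tris(benzyloxy)-11-[(1S,2S)-2-butylcyclopropyl]undec-6-en-2-yl]hexanamide | OCCCC[C@@H](OCc1ccccc1)C(=O)N[C@@H](COCc1ccccc1)[C@H](OCc1ccccc1)[C@H](OCc1ccccc1)C/C=C/CCCC[C@H]1C[C@@H]1CCCC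
F2 | step 16 | 6-O-(p-toluenesulfonate) of F1 | Cc1ccc(cc1)S(=O)(=O)OCCCC[C@@H](OCc1ccccc1)C(=O)N[C@@H](COCc1ccccc1)[C@H](OCc1ccccc1)[C@H](OCc1ccccc1)C/C=C/CCCC[C@H]1C[C@@H]1CCCC
F3 | step 16 | nonadecylmagnesium bromide | CCCCCCCCCCCCCCCCCCC[Mg]Br
F4 | step 11 | (2R,3S,4R)-1,3,4-tris(benzyloxy)-6-[(1-phenyl-1H-tetrazol-5-yl)sulfonyl]hexan-2-ol | O[C@H](COCc1ccccc1)[C@H](OCc1ccccc1)[C@H](OCc1ccccc1)CCS(=O)(=O)c1nnnn1-c1ccccc1
F5 | step 11 | (2R,3S,4R,6E)-1,3,4-tris(benzyloxy)-11-[(1S,2S)-2-butylcyclopropyl]undec-6-en-2-ol | O[C@H](COCc1ccccc1)[C@H](OCc1ccccc1)[C@H](OCc1ccccc1)C/C=C/CCCC[C@H]1C[C@@H]1CCCC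
F6 | step 11 | 2-O-methanesulfonate of F5 | CS(=O)(=O)O[C@H](COCc1ccccc1)[C@H](OCc1ccccc1)[C@H](OCc1ccccc1)C/C=C/CCCC[C@H]1C[C@@H]1CCCC
F0 | step 17 | none | none
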